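The easy step comes first: I set out the flasks and readings, then add product and substrate along each row.

| flask | substrate | coupling partner | free catalyst | temperature | remark | time |
|---|---|---|---|---|---|---|
| amber | 0.20 mM | 0.40 mM | 2 µM | 70 °C | the very flask that is asked about, followed so far |  |
| teal | 0.20 mM | 0.27 mM | 2 µM | 70 °C | run made earlier |  |
| flask | 0.20 mM | 0.400 mM | 2.0 µM | 70 °C |  | 2.5 h |

| run | time / min | product / % | substrate / % |
|---|---|---|---|
| amber | 10.0 | 59.2 | 41.4 |
| amber | 15.0 | 62.4 | 37.8 |
| amber | 25.0 | 63.5 | 36.6 |
| amber | 40.0 | 63.6 | 37.0 |
| amber | 80.0 | 63.7 | 36.5 |
| amber | 120 | 64.5 | 35.8 |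
| teal | 0.500 | 8.0 | 91.0 |
| teal | 0.833 | 13.9 | 86.3 |
| teal | 1.33 | 20.1 | 80.4 |
| teal | 2.00 | 26.9 | 72.9 |
| teal | 4.00 | 41.8 | 58.3 |
| teal | 6.00 | 49.7 | 49.7 |

(each reading ± 0.5 percentage points)

- product that was removed still counts
- additions bring no volume worth counting
- the earlier runs do not show what temperature does; that part of a forecast is a guess

- product, in percent of the substrate first charged, at 2.5 h
- what to do for the largest gain in product; "none" if nothing gains more than 2 percentage points (dusk / autumn / midnight / winter / noon / none)
- product present, with what was taken out counted in, in percent of the substrate first charged, after autumn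
- product present, with what was taken out counted in, in percent of the substrate first charged, after noon

- dusk: at 2.5 h add free catalyst, 100% of the amount charged, then wait 80 min
- autumn: at 2.5 h add coupling partner, 50.0% of the amount charged, then wait 80 min
- midnight: change nothing and wait 80 min more
- winter: at 2.5 h take out 90% of the product then present, then wait 80 min
- noon: at 2.5 h raise the temperature by 15 K, then wait 80 min

At 80.0 min the amber run sums to 100%, so the readings account for the charged substrate. What I watch is the fall of substrate per unit of substrate, a pseudo-first-order constant. In the first instants, read from the teal run up to 0.500 min, it is 0.189 /min. In the middle, between 4.00 min and 6.00 min of the teal run, it is 0.0798 /min, which is lower. Near the end, between 10.0 min and 15.0 min of the amber run, it is 0.0182 /min. From 25.0 min on, the amber substrate stays between 35.8% and 37.0%, with a scatter of 0.5 percentage points.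

The amber run stops with 36.5% of its substrate and, at one partner per product, 68.1% of its coupling partner present, so neither reagent has run out. Is that an equilibrium? The quotient [product]/([substrate][coupling partner]) is 6.40 /mM at the amber stop. The teal run reads 5.86 /mM at 6.00 min, and its constant over its last two readings is higher than the amber constant near the end. The teal readings end before any stop, so this is no proof, but I read the amber stop as a dying catalyst.

Suppose that, at one temperature, the constant follows the live catalyst and the catalyst lasts equally long whatever the [substrate]; then equal charges of catalyst take substrate down by equal fractions. I therefore carry the reach: ln([substrate]start/[substrate]stop) per µM of catalyst charged, read from the amber run as 0.504 /µM.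

For the flask, a copy of the amber run, I commit to about 63.7% at 2.5 h. Waiting, more partner, removing product and heating bring no fresh catalyst, so on my reading I expect no gain from them, though the heating is a guess. A fresh dose should take the remaining substrate down by the same fraction, a gain of 23 points, so I choose dusk.

The forecast gives 64% at 2.5 h, 64.2% after autumn and 63% after noon, and it picks winter, where I pick dusk: “More catalyst or waiting then changes nothing”.

The flask gives 63.3%, 63.3% after autumn and 63.3% after noon. The best choice is dusk, which gains 23 points, while winter gains 0 points.

    coupling partner + free catalyst → catalyst intermediate A (k = 5000 /M/s, Ea = 23.0 kJ/mol)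
    catalyst intermediate A ⇌ catalyst intermediate B (K = 1.40, k = 52.0 /s, Ea = 74.0 kJ/mol, ΔH = −3.00 kJ/mol)
    substrate + catalyst intermediate B ⇌ catalyst intermediate C (K = 1800 /M, k = 13000 /M/s, Ea = 17.0 kJ/mol, ΔH = −11.0 kJ/mol)
    catalyst intermediate C → free catalyst + product (k = 3.20 /s, Ea = 92.0 kJ/mol)
    catalyst intermediate A → spent catalyst (k = 0.0110 /s, Ea = 104 kJ/mol)
    (constants at 70 °C)

At 150 min the flask holds 100% of its catalyst as spent catalyst, with 36.7% of its substrate unconverted. The reach applied to that substrate gives 23 points for dusk. A neighbouring flask, charged with 0.0080 mM of free catalyst, should keep 1.77% of its substrate by the same reach. At 150 min that flask holds 98.2% product, with 49% of its coupling partner left and 1.77% of its substrate.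

(The runs were generated by integration for substances that don't exist, and the scatter is random.)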